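**Retrosynthetic overview**
- Target ⇐ O‑methylation of 2,4‑dibromo‑6‑(2,4‑dibromophenoxy)phenol ⇐ OH‑directed ortho/para dibromination of 2‑(2,4‑dibromophenoxy)phenol.
- That phenol ⇐ dehydrogenative aromatization of 2‑(2,4‑dibromophenoxy)cyclohex‑2‑en‑1‑one, so the oxygenated ring A is built de novo.
- Cyclohexenone ⇐ decarboxylative intramolecular aldol condensation ⇐ intermolecular Michael addition of tert‑butyl 4‑(2,4‑dibromophenoxy)‑3‑oxobutanoate to acrolein (key C–C bond).
- β‑Keto ester ⇐ crossed Claisen condensation of tert‑butyl acetate with methyl (2,4‑dibromophenoxy)acetate ⇐ 2,4‑dibromophenol + methyl bromoacetate.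
- Ring order: ring B is bought as 2,4‑dibromophenol; ring A is the only ring formed (cyclohexenone, then arene).

Assumption: the target is achiral, so no stereocontrol is needed; the stereocentres in 8, 9, 11 and 13 are racemic or mixed and are destroyed on the way.

**Step 1**
Reactants: 1 2,4‑dibromophenol; 2 methyl bromoacetate
Product: 3 methyl 2‑(2,4‑dibromophenoxy)acetate
Conditions: K2CO3 (1.5 equiv), acetone, reflux
Reagents that add atoms: none
Why: Williamson ether synthesis of an acidic phenol with an activated primary α‑bromo ester is clean SN2 O‑alkylation.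

**Step 2**
Reactants: 3 methyl 2‑(2,4‑dibromophenoxy)acetate; 4 tert‑butyl acetate
Product: 6 tert‑butyl 4‑(2,4‑dibromophenoxy)‑3‑oxobutanoate, via tert‑butyl acetate lithium enolate 5 (not isolated)
Conditions: LiHMDS (2.3 equiv), t‑BuOAc (2.4 equiv), THF, −78 °C; then 3, −78 → −30 °C; 1 M HCl quench
Reagents that add atoms: none
Why: Crossed Claisen condensation of a preformed, non‑self‑condensing tert‑butyl ester enolate with the electrophilic aryloxyacetate, driven by deprotonation of the β‑keto ester product, with no free amide base or alkyllithium left to attack the aryl bromides.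

**Step 3**
Reactants: 6 tert‑butyl 4‑(2,4‑dibromophenoxy)‑3‑oxobutanoate; 7 acrolein
Product: 8 tert‑butyl 2‑[2‑(2,4‑dibromophenoxy)acetyl]‑5‑oxopentanoate (racemic)
Conditions: acrolein (1.1 equiv, slow addition), Et3N (10 mol%), CH2Cl2, −20 → 0 °C
Reagents that add atoms: none
Why: Amine‑catalysed Michael addition of the doubly activated C‑2 carbon of the β‑keto ester to acrolein joins the two fragments; the new stereocentre is labile and irrelevant.

**Step 4**
Reactants: 8 tert‑butyl 2‑[2‑(2,4‑dibromophenoxy)acetyl]‑5‑oxopentanoate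
Product: 12 2‑(2,4‑dibromophenoxy)cyclohex‑2‑en‑1‑one, via keto acid 9 (not isolated), via keto aldehyde 10 (not isolated), via aldol 11 (not isolated)
Conditions: TsOH·H2O (20 mol%), toluene, 80 °C
Reagents that add atoms: none
Why: Acid cleaves the tert‑butyl ester and the β‑keto acid decarboxylates, then the only geometrically possible intramolecular aldol condensation (aryloxy‑side enol onto the aldehyde, 6‑ring) and dehydration give the conjugated enone.

**Step 5**
Reactants: 12 2‑(2,4‑dibromophenoxy)cyclohex‑2‑en‑1‑one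
Product: 14 2‑(2,4‑dibromophenoxy)phenol, via 6‑iodo enone 13 (not isolated)
Conditions: I2 (20 mol%), DMSO, 90 °C, N2
Reagents that add atoms: none
Why: Iodine‑catalysed oxidative aromatization (α′‑iodination, loss of HI, dienone–phenol tautomerization) with DMSO reoxidizing HI, under which aryl bromides are inert.

**Step 6**
Reactants: 14 2‑(2,4‑dibromophenoxy)phenol
Product: 15 2,4‑dibromo‑6‑(2,4‑dibromophenoxy)phenol
Conditions: Br2 (2.05 equiv), AcOH, rt
Reagents that add atoms: bromine, BrBr
Why: Electrophilic aromatic bromination is directed by the free OH to its open ortho and para positions, while the already dibrominated aryloxy ring is far less reactive.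

**Step 7**
Reactants: 15 2,4‑dibromo‑6‑(2,4‑dibromophenoxy)phenol
Product: 16 1,5‑dibromo‑3‑(2,4‑dibromophenoxy)‑2‑methoxybenzene
Conditions: MeI (1.5 equiv), K2CO3, DMF, rt
Reagents that add atoms: iodomethane, CI
Why: Williamson O‑methylation of the acidic, flanked phenoxide with unhindered methyl iodide gives the target.

**Compound list**
1 | 2,4‑dibromophenol | Oc1ccc(Br)cc1Br | starting material
2 | methyl bromoacetate | COC(=O)CBr | starting material
3 | methyl 2‑(2,4‑dibromophenoxy)acetate | COC(=O)COc1ccc(Br)cc1Br | intermediate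
4 | tert‑butyl acetate | CC(=O)OC(C)(C)C | starting material
5 | tert‑butyl acetate lithium enolate (lithium 1‑tert‑butoxyethen‑1‑olate, formed in situ) | C=C([O-])OC(C)(C)C.[Li+] | intermediate
6 | tert‑butyl 4‑(2,4‑dibromophenoxy)‑3‑oxobutanoate | CC(C)(C)OC(=O)CC(=O)COc1ccc(Br)cc1Br | intermediate
7 | acrolein (prop‑2‑enal) | C=CC=O | starting material
8 | tert‑butyl 2‑[2‑(2,4‑dibromophenoxy)acetyl]‑5‑oxopentanoate (racemic) | CC(C)(C)OC(=O)C(CCC=O)C(=O)COc1ccc(Br)cc1Br | intermediate
9 | keto acid: 2‑[2‑(2,4‑dibromophenoxy)acetyl]‑5‑oxopentanoic acid (racemic, in situ) | OC(=O)C(CCC=O)C(=O)COc1ccc(Br)cc1Br | intermediate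
10 | keto aldehyde: 6‑(2,4‑dibromophenoxy)‑5‑oxohexanal (in situ) | O=CCCCC(=O)COc1ccc(Br)cc1Br | intermediate
11 | aldol: 2‑(2,4‑dibromophenoxy)‑3‑hydroxycyclohexan‑1‑one (diastereomer mixture, in situ) | O=C1CCCC(O)C1Oc1ccc(Br)cc1Br | intermediate
12 | 2‑(2,4‑dibromophenoxy)cyclohex‑2‑en‑1‑one | O=C1CCCC=C1Oc1ccc(Br)cc1Br | intermediate
13 | 6‑iodo enone: 2‑(2,4‑dibromophenoxy)‑6‑iodocyclohex‑2‑en‑1‑one (racemic, in situ) | O=C1C(I)CCC=C1Oc1ccc(Br)cc1Br | intermediate
14 | 2‑(2,4‑dibromophenoxy)phenol | Oc1ccccc1Oc1ccc(Br)cc1Br | intermediate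
15 | 2,4‑dibromo‑6‑(2,4‑dibromophenoxy)phenol | Oc1c(Br)cc(Br)cc1Oc1ccc(Br)cc1Br | intermediate
16 | 1,5‑dibromo‑3‑(2,4‑dibromophenoxy)‑2‑methoxybenzene (achiral) | COc1c(Br)cc(Br)cc1Oc1ccc(Br)cc1Br | target

**Totals**
Total step count: 7. Longest linear sequence: 7 steps (fully linear from 1).

**Steps most likely to fail**

Step 3 (Michael addition to acrolein). The risks are double addition and acrolein polymerization. The fallback sets out from 6 and comes back at 8. It replaces the conjugate addition by C‑alkylation of 6 with 2‑(2‑bromoethyl)‑1,3‑dioxolane (K2CO3, cat. NaI, DMF, 60 °C) to give tert‑butyl 2‑[2‑(2,4‑dibromophenoxy)acetyl]‑4‑(1,3‑dioxolan‑2‑yl)butanoate F1. Mild acetal hydrolysis (PPTS, acetone/H2O, 50 °C) then unmasks the aldehyde to give 8, leaving the tert‑butyl ester intact.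

Step 4 (acid cascade). The risks are slow enolization on the aryloxy side, pyran formation, and acid‑induced cyclodehydration of the α‑aryloxy ketone towards a benzofuran. The fallback sets out from 8 and comes back at 12. It separates ring closure from decarboxylation. A piperidine/AcOH‑mediated intramolecular aldol condensation (toluene, 60 °C, 4 Å MS), the textbook base/amine Robinson closure at the γ‑carbon of a β‑keto ester, gives tert‑butyl 3‑(2,4‑dibromophenoxy)‑2‑oxocyclohex‑3‑ene‑1‑carboxylate F2. TFA/CH2Cl2 at rt then gives 3‑(2,4‑dibromophenoxy)‑2‑oxocyclohex‑3‑ene‑1‑carboxylic acid F3, which decarboxylates on warming in toluene (80 °C) to 12.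

Step 5 (aromatization). The risks are iodination of the electron‑rich phenol product and Kornblum‑type over‑oxidation of the α′‑iodo ketone. The fallback sets out from 12 and comes back at 14. Soft enolization (TMSOTf, Et3N, CH2Cl2, 0 °C) gives the cross‑conjugated silyl dienol ether {[6‑(2,4‑dibromophenoxy)cyclohexa‑1,5‑dien‑1‑yl]oxy}trimethylsilane F4. Dehydrogenation with DDQ (1.1 equiv, toluene, rt) and work‑up with 1 M HCl removes the silyl group and delivers 14 without any halogenating agent present.

**Further compounds**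
F1 | step 3 | tert‑butyl 2‑[2‑(2,4‑dibromophenoxy)acetyl]‑4‑(1,3‑dioxolan‑2‑yl)butanoate (racemic) | CC(C)(C)OC(=O)C(CCC1OCCO1)C(=O)COc1ccc(Br)cc1Br
F2 | step 4 | tert‑butyl 3‑(2,4‑dibromophenoxy)‑2‑oxocyclohex‑3‑ene‑1‑carboxylate (racemic) | CC(C)(C)OC(=O)C1CCC=C(Oc2ccc(Br)cc2Br)C1=O
F3 | step 4 | 3‑(2,4‑dibromophenoxy)‑2‑oxocyclohex‑3‑ene‑1‑carboxylic acid (racemic) | OC(=O)C1CCC=C(Oc2ccc(Br)cc2Br)C1=O
F4 | step 5 | {[6‑(2,4‑dibromophenoxy)cyclohexa‑1,5‑dien‑1‑yl]oxy}trimethylsilane | C[Si](C)(C)OC1=CCCC=C1Oc1ccc(Br)cc1Br
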